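**Plan**

- Retrosynthesis: first the two phenol O–Si bonds, then the exocyclic C3=CH–aryl bond (aldol/elimination with the syringaldehyde unit), then in one cut the ring bonds O1–C5 and C3–C4 of the butyrolactone, then the S–C(alkyne) bond and the aryl–CH2 bond.
- Enabling feature: in the lactone ring (O1, C2, C3, C4, C5), C5 is a heteroatom-bearing carbon next to the stereogenic C4. C4–C5 is therefore the C=C of an alkenyl sulfoxide with sulfur on C5, and O1–C2–C3 is a ketene plus the sulfinyl oxygen.
- Forward: aryl bromide → propargyl arene → alkynyl sulfoxide → (Z)-alkenyl sulfoxide → sulfoxide/dichloroketene lactonization (builds the only new ring) → Raney nickel removes both Cl and the S-tolyl group → aldol/elimination adds the benzylidene → desilylation.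
- Stereochemistry: C4 comes from the sulfur stereocentre of (−)-menthyl (S)-p-toluenesulfinate, passed from S to C in the [3,3] shift; the (E)-alkene comes from thermodynamic control in the elimination.

Key step: step 5

Remark (assumption): lactone numbering is O1, C2(=O), C3, C4, C5. The C5 configuration written for 14 (cis to the benzyl group) and the 3,4-trans relationship written for 20 are those expected from the mechanisms; both are erased later (steps 6 and 9).

**Step 1**
Reactants: 1 4-bromo-2-methoxyphenol; 2 chlorotriisopropylsilane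
Product: 3 (4-bromo-2-methoxyphenoxy)triisopropylsilane
Conditions: TIPSCl, imidazole, DMF, rt
Reagents that add atoms: chlorotriisopropylsilane (2), CC(C)[Si](Cl)(C(C)C)C(C)C
Why: Imidazole-promoted silyl ether formation on a phenol; the aryl TIPS ether is chosen because it should survive Grignard reagents, Zn/acid chloride, Raney nickel and LDA and leave with fluoride at the end.

**Step 2**
Reactants: 3 (4-bromo-2-methoxyphenoxy)triisopropylsilane; 4 methoxyallene
Product: 6 triisopropyl[2-methoxy-4-(prop-2-yn-1-yl)phenoxy]silane, via arylmagnesium bromide 5 (not isolated)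
Conditions: Mg, THF, reflux; then CuBr (5 mol %), 4, −20 °C → rt; aqueous work-up
Reagents that add atoms: methoxyallene (4), COC=C=C
Why: Copper-catalysed SN2′-type substitution of a Grignard reagent on methoxyallene (carbocupration of the terminal C=C, then β-elimination of methoxide) should give the propargyl arene ArCH2C≡CH directly.

**Step 3**
Reactants: 6 triisopropyl[2-methoxy-4-(prop-2-yn-1-yl)phenoxy]silane; 7 (1R,2S,5R)-(−)-menthyl (S)-p-toluenesulfinate
Product: 9 (S)-triisopropyl{2-methoxy-4-[3-(p-tolylsulfinyl)prop-2-yn-1-yl]phenoxy}silane, via alkynylmagnesium bromide 8 (not isolated)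
Conditions: EtMgBr, THF, 0 °C → rt; then 7, toluene, −20 °C
Reagents that add atoms: (1R,2S,5R)-(−)-menthyl (S)-p-toluenesulfinate (7), Cc1ccc(cc1)[S@@](=O)O[C@@H]1C[C@H](C)CC[C@H]1C(C)C
Why: Andersen sulfoxide synthesis, in which the alkynyl Grignard reagent displaces mentholate with inversion at sulfur and so installs the sulfur stereocentre that later controls C4.

**Step 4**
Reactants: 9 (S)-triisopropyl{2-methoxy-4-[3-(p-tolylsulfinyl)prop-2-yn-1-yl]phenoxy}silane
Product: 10 (R,Z)-triisopropyl{2-methoxy-4-[3-(p-tolylsulfinyl)prop-2-en-1-yl]phenoxy}silane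
Conditions: H2 (1 atm), RhCl(PPh3)3 (10 mol %), benzene, rt
Reagents that add atoms: none
Why: Homogeneous syn-semihydrogenation with Wilkinson's catalyst should add both hydrogens to one face of the triple bond and stop at the (Z)-alkenyl sulfoxide, the hindered sulfinyl alkene being a poor ligand for rhodium; sulfur keeps its geometry (the descriptor changes from S to R only through the CIP priorities).

**Step 5**
Reactants: 10 (R,Z)-triisopropyl{2-methoxy-4-[3-(p-tolylsulfinyl)prop-2-en-1-yl]phenoxy}silane; 11 trichloroacetyl chloride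
Product: 14 (4S,5R)-3,3-dichloro-4-[3-methoxy-4-(triisopropylsilyloxy)benzyl]-5-(p-tolylsulfanyl)dihydrofuran-2(3H)-one, via acyloxysulfonium enolate 12 (not isolated), via thionium carboxylate 13 (not isolated)
Conditions: Cl3CCOCl, Zn–Cu, Et2O, 0 °C → rt
Reagents that add atoms: trichloroacetyl chloride (11), ClC(Cl)(Cl)C(Cl)=O, delivered in the flask as dichloroketene, ClC(Cl)=C=O
Why: The sulfinyl oxygen of 10, the most nucleophilic site present, should add to dichloroketene to give the acyloxysulfonium enolate 12, whose six-atom array Cl2C=C(O−)–O–S+–C5=C4 undergoes a [3,3]-sigmatropic shift that makes the C3–C4 bond and breaks S–O, after which the carboxylate of 13 adds to the thionium carbon and makes the O1–C5 bond (Pummerer-type termination). The closest known reaction type is the ketene lactonization of enantiopure alkenyl p-tolyl sulfoxides with dichloroketene (Marino lactonization). The lactone ring closes by 5-exo-trig addition of the carboxylate oxygen to the exocyclic C=S+ bond. C4 is controlled by the sulfur stereocentre: with the benzyl-bearing CH2 cis to sulfur, allylic strain keeps the sulfur lone pair eclipsed with the C=C bond, so the S–O bond and the enolate carbon sit over one face of C4 while the p-tolyl group points away, and the (R)-sulfoxide should give the C4 geometry of the target; C5 is expected cis to the benzyl group through suprafacial collapse of 13 and is erased in step 6. The step needs facial selectivity and the regiochemistry carbon-to-C4/oxygen-to-C5, both fixed by the cyclic array and the Z geometry; [2+2] addition of the ketene to the electron-poor alkene or attack on the silylated arene is not expected to compete.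

**Step 6**
Reactants: 14 (4S,5R)-3,3-dichloro-4-[3-methoxy-4-(triisopropylsilyloxy)benzyl]-5-(p-tolylsulfanyl)dihydrofuran-2(3H)-one
Product: 15 (R)-4-[3-methoxy-4-(triisopropylsilyloxy)benzyl]dihydrofuran-2(3H)-one
Conditions: Raney Ni (W-2, excess), EtOH, rt
Reagents that add atoms: none
Why: Raney nickel hydrogenolysis (reductive desulfurization of the S,O-acetal carbon and reductive dechlorination α to the carbonyl) should remove all three helper atoms at once, turning C5 into the CH2–O of the target without touching C4.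

**Step 7**
Reactants: 16 syringaldehyde (4-hydroxy-3,5-dimethoxybenzaldehyde); 17 tert-butylchlorodimethylsilane
Product: 18 4-(tert-butyldimethylsilyloxy)-3,5-dimethoxybenzaldehyde
Conditions: TBSCl, imidazole, DMF, rt
Reagents that add atoms: tert-butylchlorodimethylsilane (17), CC(C)(C)[Si](C)(C)Cl
Why: Imidazole-promoted silylation of the phenol masks the acidic OH for the enolate chemistry and gives a group that leaves in the same fluoride step as the TIPS ether.

**Step 8**
Reactants: 15 (R)-4-[3-methoxy-4-(triisopropylsilyloxy)benzyl]dihydrofuran-2(3H)-one; 18 4-(tert-butyldimethylsilyloxy)-3,5-dimethoxybenzaldehyde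
Product: 20 (3S,4R)-3-{[4-(tert-butyldimethylsilyloxy)-3,5-dimethoxyphenyl](hydroxy)methyl}-4-[3-methoxy-4-(triisopropylsilyloxy)benzyl]dihydrofuran-2(3H)-one (carbinol epimers), via lithium enolate 19 (not isolated)
Conditions: LDA, THF, −78 °C; then 18, −78 °C; AcOH quench
Reagents that add atoms: 4-(tert-butyldimethylsilyloxy)-3,5-dimethoxybenzaldehyde (18), COc1cc(C=O)cc(OC)c1O[Si](C)(C)C(C)(C)C
Why: Lithium enolate aldol addition, in which the aldehyde should approach C3 anti to the C4 benzyl group; the two new centres need no control because step 9 removes them.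

**Step 9**
Reactants: 20 (3S,4R)-3-{[4-(tert-butyldimethylsilyloxy)-3,5-dimethoxyphenyl](hydroxy)methyl}-4-[3-methoxy-4-(triisopropylsilyloxy)benzyl]dihydrofuran-2(3H)-one
Product: 22 (R,E)-3-[4-(tert-butyldimethylsilyloxy)-3,5-dimethoxybenzylidene]-4-[3-methoxy-4-(triisopropylsilyloxy)benzyl]dihydrofuran-2(3H)-one, via benzylic mesylate 21 (not isolated)
Conditions: MsCl, Et3N, CH2Cl2, 0 °C; then DBU, rt
Reagents that add atoms: none
Why: Mesylation followed by DBU-promoted E1cB elimination should give the conjugated (E)-benzylidene lactone (aryl anti to the lactone carbonyl) as the thermodynamically favoured isomer from both carbinol epimers.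

**Step 10**
Reactants: 22 (R,E)-3-[4-(tert-butyldimethylsilyloxy)-3,5-dimethoxybenzylidene]-4-[3-methoxy-4-(triisopropylsilyloxy)benzyl]dihydrofuran-2(3H)-one
Product: 23 (R,E)-3-(4-hydroxy-3,5-dimethoxybenzylidene)-4-(4-hydroxy-3-methoxybenzyl)dihydrofuran-2(3H)-one
Conditions: TBAF, AcOH (1:1), THF, 0 °C → rt
Reagents that add atoms: none
Why: Fluoride-mediated cleavage of both aryl silyl ethers (desilylation), buffered with acetic acid so that the phenoxides are protonated at once and the base-sensitive benzylidene lactone is neither isomerized nor opened.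

**Compound list**

1 | 4-bromo-2-methoxyphenol | COc1cc(Br)ccc1O | starting material
2 | chlorotriisopropylsilane | CC(C)[Si](Cl)(C(C)C)C(C)C | starting material
3 | (4-bromo-2-methoxyphenoxy)triisopropylsilane | COc1cc(Br)ccc1O[Si](C(C)C)(C(C)C)C(C)C | intermediate
4 | methoxyallene (1-methoxypropa-1,2-diene) | COC=C=C | starting material
5 | [3-methoxy-4-(triisopropylsilyloxy)phenyl]magnesium bromide | COc1cc([Mg]Br)ccc1O[Si](C(C)C)(C(C)C)C(C)C | intermediate (not isolated)
6 | triisopropyl[2-methoxy-4-(prop-2-yn-1-yl)phenoxy]silane | C#CCc1ccc(O[Si](C(C)C)(C(C)C)C(C)C)c(OC)c1 | intermediate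
7 | (1R,2S,5R)-(−)-menthyl (S)-p-toluenesulfinate | Cc1ccc(cc1)[S@@](=O)O[C@@H]1C[C@H](C)CC[C@H]1C(C)C | starting material
8 | {3-[3-methoxy-4-(triisopropylsilyloxy)phenyl]prop-1-yn-1-yl}magnesium bromide | Br[Mg]C#CCc1ccc(O[Si](C(C)C)(C(C)C)C(C)C)c(OC)c1 | intermediate (not isolated)
9 | (S)-triisopropyl{2-methoxy-4-[3-(p-tolylsulfinyl)prop-2-yn-1-yl]phenoxy}silane | Cc1ccc(cc1)[S@](=O)C#CCc1ccc(O[Si](C(C)C)(C(C)C)C(C)C)c(OC)c1 | intermediate
10 | (R,Z)-triisopropyl{2-methoxy-4-[3-(p-tolylsulfinyl)prop-2-en-1-yl]phenoxy}silane | Cc1ccc(cc1)[S@](=O)/C=C\Cc1ccc(O[Si](C(C)C)(C(C)C)C(C)C)c(OC)c1 | intermediate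
11 | trichloroacetyl chloride | ClC(Cl)(Cl)C(Cl)=O | starting material
12 | acyloxysulfonium enolate (O-acylated sulfoxide zwitterion) | Cc1ccc(cc1)[S@+](OC([O-])=C(Cl)Cl)/C=C\Cc1ccc(O[Si](C(C)C)(C(C)C)C(C)C)c(OC)c1 | intermediate (not isolated)
13 | thionium carboxylate (rearranged zwitterion) | [O-]C(=O)C(Cl)(Cl)[C@@H](Cc1ccc(O[Si](C(C)C)(C(C)C)C(C)C)c(OC)c1)C=[S+]c1ccc(C)cc1 | intermediate (not isolated)
14 | (4S,5R)-3,3-dichloro-4-[3-methoxy-4-(triisopropylsilyloxy)benzyl]-5-(p-tolylsulfanyl)dihydrofuran-2(3H)-one | O=C1O[C@H](Sc2ccc(C)cc2)[C@H](Cc2ccc(O[Si](C(C)C)(C(C)C)C(C)C)c(OC)c2)C1(Cl)Cl | intermediate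
15 | (R)-4-[3-methoxy-4-(triisopropylsilyloxy)benzyl]dihydrofuran-2(3H)-one | COc1cc(C[C@H]2COC(=O)C2)ccc1O[Si](C(C)C)(C(C)C)C(C)C | intermediate
16 | syringaldehyde | COc1cc(C=O)cc(OC)c1O | starting material
17 | tert-butylchlorodimethylsilane | CC(C)(C)[Si](C)(C)Cl | starting material
18 | 4-(tert-butyldimethylsilyloxy)-3,5-dimethoxybenzaldehyde | COc1cc(C=O)cc(OC)c1O[Si](C)(C)C(C)(C)C | intermediate
19 | lithium enolate of 15 | COc1cc(C[C@H]2COC(O[Li])=C2)ccc1O[Si](C(C)C)(C(C)C)C(C)C | intermediate (not isolated)
20 | (3S,4R)-3-{[4-(tert-butyldimethylsilyloxy)-3,5-dimethoxyphenyl](hydroxy)methyl}-4-[3-methoxy-4-(triisopropylsilyloxy)benzyl]dihydrofuran-2(3H)-one, carbinol epimers | COc1cc(C[C@H]2COC(=O)[C@@H]2C(O)c2cc(OC)c(O[Si](C)(C)C(C)(C)C)c(OC)c2)ccc1O[Si](C(C)C)(C(C)C)C(C)C | intermediate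
21 | methanesulfonate of 20 | COc1cc(C[C@H]2COC(=O)[C@@H]2C(OS(C)(=O)=O)c2cc(OC)c(O[Si](C)(C)C(C)(C)C)c(OC)c2)ccc1O[Si](C(C)C)(C(C)C)C(C)C | intermediate (not isolated)
22 | (R,E)-3-[4-(tert-butyldimethylsilyloxy)-3,5-dimethoxybenzylidene]-4-[3-methoxy-4-(triisopropylsilyloxy)benzyl]dihydrofuran-2(3H)-one | COc1cc(C[C@H]2COC(=O)/C2=C/c2cc(OC)c(O[Si](C)(C)C(C)(C)C)c(OC)c2)ccc1O[Si](C(C)C)(C(C)C)C(C)C | intermediate
23 | (R,E)-3-(4-hydroxy-3,5-dimethoxybenzylidene)-4-(4-hydroxy-3-methoxybenzyl)dihydrofuran-2(3H)-one | COc1cc(C[C@H]2COC(=O)/C2=C/c2cc(OC)c(O)c(OC)c2)ccc1O | target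

**Totals**

Total step count: 10. Longest linear sequence: 9 (steps 1–6 and 8–10); step 7 is a one-step side branch.

**Steps most likely to fail, with fallbacks**

Step 5. The O-acylated sulfoxide may lose a proton from the allylic, benzylic CH2 instead of rearranging. Zinc may deoxygenate the sulfoxide. The facial preference may be eroded if the lone-pair-eclipsed conformer is not the only one that reacts. The fallback takes the C4 centre from the chiral pool instead of from sulfur. It sets out from the aryl Grignard reagent 5 (made from 3 as in step 2) and comes back to the route at 15, bypassing steps 3–6. Diethyl malonate and (R)-epichlorohydrin (NaOEt, EtOH, reflux) should give ethyl (1S,5R)-2-oxo-3-oxabicyclo[3.1.0]hexane-1-carboxylate F1. Copper-catalysed homoconjugate addition of 5 (CuI cat., THF, −30 °C) should open the activated cyclopropane at its CH2 carbon and give ethyl (4R)-4-[3-methoxy-4-(triisopropylsilyloxy)benzyl]-2-oxotetrahydrofuran-3-carboxylate F2, with C4 carried over unchanged from the epichlorohydrin carbon. Krapcho dealkoxycarbonylation (LiCl, wet DMSO, 130 °C) should then give 15.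

Step 4 (together with step 3). The hydrogenation may run on to the saturated sulfoxide or be slowed by sulfur binding to rhodium, and the propargylic, benzylic CH2 may isomerize to an allene under the basic conditions of step 3. The fallback fixes the Z geometry before sulfur is introduced. It sets out from alkyne 6 and comes back at 10. Iodination (NIS, AgNO3 cat., acetone) should give [4-(3-iodoprop-2-yn-1-yl)-2-methoxyphenoxy]triisopropylsilane F3. Diimide reduction (2-nitrobenzenesulfonyl hydrazide, Et3N, THF/i-PrOH) should give (Z)-[4-(3-iodoprop-2-en-1-yl)-2-methoxyphenoxy]triisopropylsilane F4. Iodine–lithium exchange with retention (t-BuLi, Et2O, −78 °C) should give the (Z)-alkenyllithium F5, which is quenched with sulfinate 7 (Andersen substitution, inversion at sulfur) to give 10.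

Step 9. The elimination may give an E/Z mixture, or the base may move the double bond into the ring (endocyclic butenolide) with loss of the C4 centre. The fallback replaces aldol/elimination by an olefination. It sets out from 15 and comes back at 22, bypassing step 8. Treatment of 15 with LDA (2.2 equiv, THF, −78 °C) and diethyl chlorophosphate should give the enol phosphate F6, which under the excess LDA should undergo 1,3-phosphorus migration to diethyl {(4S)-4-[3-methoxy-4-(triisopropylsilyloxy)benzyl]-2-oxotetrahydrofuran-3-yl}phosphonate F7. Horner–Wadsworth–Emmons reaction of F7 with aldehyde 18 under mild conditions (LiCl, DBU, MeCN, rt) should give 22 with the E geometry usual for α-phosphono lactones and aryl aldehydes.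

**Further compounds**

F1 | step 5 | ethyl (1S,5R)-2-oxo-3-oxabicyclo[3.1.0]hexane-1-carboxylate | CCOC(=O)[C@]12C[C@H]1COC2=O
F2 | step 5 | ethyl (4R)-4-[3-methoxy-4-(triisopropylsilyloxy)benzyl]-2-oxotetrahydrofuran-3-carboxylate (C3 epimers) | CCOC(=O)C1C(=O)OC[C@@H]1Cc1ccc(O[Si](C(C)C)(C(C)C)C(C)C)c(OC)c1
F3 | step 4 | [4-(3-iodoprop-2-yn-1-yl)-2-methoxyphenoxy]triisopropylsilane | IC#CCc1ccc(O[Si](C(C)C)(C(C)C)C(C)C)c(OC)c1
F4 | step 4 | (Z)-[4-(3-iodoprop-2-en-1-yl)-2-methoxyphenoxy]triisopropylsilane | I/C=C\Cc1ccc(O[Si](C(C)C)(C(C)C)C(C)C)c(OC)c1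
F5 | step 4 | (Z)-{3-[3-methoxy-4-(triisopropylsilyloxy)phenyl]prop-1-en-1-yl}lithium | [Li]/C=C\Cc1ccc(O[Si](C(C)C)(C(C)C)C(C)C)c(OC)c1
F6 | step 9 | diethyl (3R)-3-[3-methoxy-4-(triisopropylsilyloxy)benzyl]-2,3-dihydrofuran-5-yl phosphate (enol phosphate of 15) | CCOP(=O)(OCC)OC1=C[C@@H](Cc2ccc(O[Si](C(C)C)(C(C)C)C(C)C)c(OC)c2)CO1
F7 | step 9 | diethyl {(4S)-4-[3-methoxy-4-(triisopropylsilyloxy)benzyl]-2-oxotetrahydrofuran-3-yl}phosphonate (C3 epimers) | CCOP(=O)(OCC)C1C(=O)OC[C@@H]1Cc1ccc(O[Si](C(C)C)(C(C)C)C(C)C)c(OC)c1
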